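Numbering: carbocycle C1 (sorbyl enol), C2 (C=O), C3 (CH3), C4 (OH), C5 (CH3, O9), C6 (H); lactone O9, C8 (C=O), C7 (CH3, N). The target is cut at C5–C6, C1–C2 and O9–C8: the run O9–C5–C4–C3–C2 with its two methyls and two oxygens is 3,5-dimethyltetronic acid, whose 2-silyloxyfuran 6 is a diene with termini C5 and C2. In one operation 6 adds across C6=C1 of E-enone 12 (from (S)-2-methylserine; C7 already carries CH3, NHBoc and the C8 ester), fluoride opens the oxygen bridge at C2, and the C5 alkoxide closes the lactone on C8: two rings, three bonds, stereocentres C5 and C6. Sorbyl chain and fumaric amide follow.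

Key step: step 7

Remark on the chemistry: the C5 configuration of 4 and 5 and the carbinol configuration of 16 are of no consequence. The first is erased in step 4 and the second in step 9, and 16 is carried as a mixture of epimers.

Step 1
Reactants: 1 ethyl (S)-lactate; 2 propanoyl chloride
Product: 3 ethyl (S)-2-(propanoyloxy)propanoate
Conditions: pyridine, DMAP (cat.), CH2Cl2, 0 °C → rt
Reagents that add atoms: none
Why: O-acylation of a secondary alcohol by an acid chloride under nucleophilic catalysis should be clean and leaves the lactate centre untouched.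

Step 2
Reactants: 3 ethyl (S)-2-(propanoyloxy)propanoate
Product: 4 (S)-4-hydroxy-3,5-dimethylfuran-2(5H)-one (3,5-dimethyltetronic acid)
Conditions: LiN(SiMe3)2 (2.2 equiv), THF, −78 → 0 °C; 1 M HCl
Reagents that add atoms: none
Why: Dieckmann condensation, in which the propanoate enolate closes the five-membered ring on the ethyl ester and deprotonation of the acidic tetronic acid by the second equivalent of base makes the closure irreversible.

Step 3
Reactants: 4 (S)-4-hydroxy-3,5-dimethylfuran-2(5H)-one
Product: 5 (S)-4-methoxy-3,5-dimethylfuran-2(5H)-one
Conditions: Me2SO4, K2CO3, acetone, reflux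
Reagents that add atoms: dimethyl sulfate, COS(=O)(=O)OC
Why: O-alkylation of the vinylogous carboxylate by a hard methylating agent should give the 4-methoxybutenolide (a vinylogous ester), the usual outcome for 3-alkyltetronic acids.

Step 4
Reactants: 5 (S)-4-methoxy-3,5-dimethylfuran-2(5H)-one
Product: 6 tert-butyl[(4-methoxy-3,5-dimethylfuran-2-yl)oxy]dimethylsilane
Conditions: TBSOTf, Et3N, CH2Cl2, 0 °C
Reagents that add atoms: tert-butyldimethylsilyl trifluoromethanesulfonate, CC(C)(C)[Si](C)(C)OS(=O)(=O)C(F)(F)F
Why: Soft enolisation (silyl triflate on the carbonyl oxygen, Et3N removes the C5 proton) gives the aromatic 2-silyloxyfuran, the standard preparation of such dienes, and the C5 stereocentre disappears.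

Step 5
Reactants: 7 (S)-2-methylserine
Product: 9 methyl (S)-2-[(tert-butoxycarbonyl)amino]-3-hydroxy-2-methylpropanoate, via methyl (S)-2-amino-3-hydroxy-2-methylpropanoate hydrochloride 8 (not isolated)
Conditions: SOCl2, MeOH, 0 °C → reflux; evaporate; Boc2O, Et3N, CH2Cl2, rt
Reagents that add atoms: methanol, CO; di-tert-butyl dicarbonate, CC(C)(C)OC(=O)OC(=O)OC(C)(C)C
Why: Fischer esterification with HCl made in the flask, then carbamate formation at the more nucleophilic nitrogen, with a quaternary stereocentre that cannot epimerise.

Step 6
Reactants: 9 methyl (S)-2-[(tert-butoxycarbonyl)amino]-3-hydroxy-2-methylpropanoate; 10 1-(triphenyl-λ5-phosphanylidene)propan-2-one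
Product: 12 methyl (S,E)-2-[(tert-butoxycarbonyl)amino]-2-methyl-5-oxohex-3-enoate, via methyl (S)-2-[(tert-butoxycarbonyl)amino]-2-methyl-3-oxopropanoate 11 (not isolated)
Conditions: Dess–Martin periodinane, CH2Cl2, rt; then 10, rt → 40 °C
Reagents that add atoms: none
Why: Dess–Martin oxidation followed in the same flask by Wittig olefination with a stabilised ylide (E-selective), so that the deformylation-prone α-formyl ester is never isolated, and the quaternary centre has no α-hydrogen to lose.

Step 7
Reactants: 6 tert-butyl[(4-methoxy-3,5-dimethylfuran-2-yl)oxy]dimethylsilane; 12 methyl (S,E)-2-[(tert-butoxycarbonyl)amino]-2-methyl-5-oxohex-3-enoate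
Product: 14 N-Boc bicyclic lactone bearing the enolised acetyl group on C1 (C4 methyl enol ether; 5S 6R 7S), via oxanorbornene silyl ketal 13 (not isolated)
Conditions: Sc(OTf)3 (10 mol %), CH2Cl2, −40 °C → rt; then Bu4NF, THF, 0 °C → rt; 1 M HCl work-up
Reagents that add atoms: none
Why: The Sc-bound enone is attacked at C6 by the nucleophilic C5 of furan 6 and the resulting enolate carbon C1 closes onto the silyloxocarbenium carbon C2 (vinylogous Mukaiyama–Michael addition and ring closure, or the same two bonds in an asynchronous endo [4+2]) to give ketal 13; fluoride then removes silicon, the C2 oxyanion expels O9 to leave the C2 ketone, and the C5 alkoxide attacks the C8 ester with loss of methoxide, the enolised β-diketone anion being the thermodynamic sink. The closest known reactions are Diels–Alder and Mukaiyama–Michael additions of 2-silyloxyfurans to enones and the opening of the resulting 7-oxanorbornene ketals to cyclohexenones. The carbocycle closes as a six-membered cycloadduct (equivalent to a 6-exo-trig closure of C1 onto C2) and the lactone by 5-exo-trig acyl substitution. C5 and C6 are set together: the acetyl group lies endo, which places the C7 group exo and therefore cis to O9 (cis ring fusion), and the alkene face is chosen by C7, whose C–N bond lies anti to the incoming furan with the small methyl outside and the ester inside, so that (7S) should lead to (5S,6R), while C1 is enolised and carries no configuration. The step needs C5-to-C6 regiochemistry, which the 2-silyloxy donor (largest coefficient at C5) and the enone β-carbon supply, γ-attack of the furan, which is normal for 2-silyloxyfurans, and lactonisation at the ester and not at the carbamate carbonyl, which the five-membered ring and the deprotonated carbamate secure.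

Step 8
Reactants: 14 N-Boc bicyclic lactone bearing the enolised acetyl group on C1; 15 (E)-crotonaldehyde
Product: 16 aldol adduct carrying the C(OH)–CH2–CH(OH)–CH=CH–CH3 chain on C1 (carbinol epimers)
Conditions: LiN(iPr)2 (3.3 equiv), THF, −78 °C; 15, −78 °C; AcOH
Reagents that add atoms: none
Why: Polyanion aldol of the Hauser–Harris type, in which the third deprotonation (after N–H and enol O–H) takes place at the acetyl methyl and this most basic terminus adds 1,2 to the enal at low temperature; the new carbinol centre is formed without control and is removed in step 9.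

Step 9
Reactants: 16 aldol adduct carrying the C(OH)–CH2–CH(OH)–CH=CH–CH3 chain on C1
Product: 17 trifluoroacetate salt of the C7 primary amine bearing the (2E,4E)-sorbyl enol on C1 (C4 methyl enol ether)
Conditions: CF3CO2H, CH2Cl2, 0 °C → rt
Reagents that add atoms: trifluoroacetic acid (counter-ion), OC(=O)C(F)(F)F
Why: Acidolysis of the Boc carbamate together with acid-promoted E1 dehydration of the allylic aldol through its allyl cation should give the fully conjugated (E,E)-dienone under thermodynamic control, the amine staying protonated and unreactive.

Step 10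
Reactants: 17 trifluoroacetate salt of the C7 primary amine bearing the sorbyl enol on C1; 18 (E)-4-(tert-butoxy)-4-oxobut-2-enoic acid
Product: 20 tert-butyl ester and C4 methyl enol ether of sorbicillactone A, via tert-butyl (E)-4-chloro-4-oxobut-2-enoate 19 (not isolated)
Conditions: 18, 1-chloro-N,N,2-trimethylprop-1-en-1-amine, CH2Cl2, 0 °C; then 17, iPr2NEt, −20 → 0 °C
Reagents that add atoms: none
Why: Amide formation with an acid chloride made under neutral conditions that spare the tert-butyl ester, the amine being set free only in the presence of excess acyl chloride so that N-acylation outruns condensation with the neighbouring enolised acyl group.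

Step 11
Reactants: 20 tert-butyl ester and C4 methyl enol ether of sorbicillactone A
Product: 21 sorbicillactone A
Conditions: CF3CO2H, CH2Cl2, rt; evaporate; 2 M HCl, THF, 40 °C
Reagents that add atoms: water, O
Why: Acidolysis of the tert-butyl ester (loss of 2-methylpropene) and acid-catalysed hydrolysis of the vinylogous methyl ester (water adds at C4, methanol leaves) in one flask without base, so that the lactone, the two Michael acceptors and the non-enolisable stereocentres C5, C6 and C7 are not put at risk.

Compound list
1 | ethyl (S)-lactate | CCOC(=O)[C@H](C)O | starting material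
2 | propanoyl chloride | CCC(=O)Cl | starting material
3 | ethyl (S)-2-(propanoyloxy)propanoate | CCOC(=O)[C@H](C)OC(=O)CC | intermediate
4 | (S)-4-hydroxy-3,5-dimethylfuran-2(5H)-one (3,5-dimethyltetronic acid) | CC1=C(O)[C@H](C)OC1=O | intermediate
5 | (S)-4-methoxy-3,5-dimethylfuran-2(5H)-one | CC1=C(OC)[C@H](C)OC1=O | intermediate
6 | tert-butyl[(4-methoxy-3,5-dimethylfuran-2-yl)oxy]dimethylsilane | COc1c(C)oc(O[Si](C)(C)C(C)(C)C)c1C | intermediate
7 | (S)-2-methylserine | C[C@](N)(CO)C(=O)O | starting material
8 | methyl (S)-2-amino-3-hydroxy-2-methylpropanoate hydrochloride | C[C@](N)(CO)C(=O)OC.Cl | intermediate (not isolated)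
9 | methyl (S)-2-[(tert-butoxycarbonyl)amino]-3-hydroxy-2-methylpropanoate | C[C@](NC(=O)OC(C)(C)C)(CO)C(=O)OC | intermediate
10 | 1-(triphenyl-λ5-phosphanylidene)propan-2-one | CC(=O)C=P(c1ccccc1)(c1ccccc1)c1ccccc1 | starting material
11 | methyl (S)-2-[(tert-butoxycarbonyl)amino]-2-methyl-3-oxopropanoate | C[C@](NC(=O)OC(C)(C)C)(C=O)C(=O)OC | intermediate (not isolated)
12 | methyl (S,E)-2-[(tert-butoxycarbonyl)amino]-2-methyl-5-oxohex-3-enoate | CC(=O)/C=C/[C@](C)(NC(=O)OC(C)(C)C)C(=O)OC | intermediate
13 | 7-oxanorbornene silyl ketal: bridgeheads C5 (CH3) and C2 (OTBS) joined by O9, C3(CH3)=C4(OCH3), C6 with the C7 amino ester chain exo, C1 with acetyl endo | CC(=O)[C@H]1[C@H]([C@](C)(NC(=O)OC(C)(C)C)C(=O)OC)[C@]2(C)O[C@@]1(O[Si](C)(C)C(C)(C)C)C(C)=C2OC | intermediate (not isolated)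
14 | N-Boc bicyclic lactone: C1=C(OH)CH3 (enolised acetyl, OH towards C2=O), C2 ketone, C3(CH3)=C4(OCH3), C5 (S; CH3, O9), C6 (R; H), cis-fused lactone O9–C8(=O)–C7 (S; CH3, NHBoc) | C/C(O)=C1/C(=O)C(C)=C(OC)[C@@]2(C)OC(=O)[C@@](C)(NC(=O)OC(C)(C)C)[C@@H]12 | intermediate
15 | (E)-crotonaldehyde | C/C=C/C=O | starting material
16 | aldol adduct of 14: chain on C1 is C(OH)–CH2–CH(OH)–CH=CH–CH3 (E alkene, carbinol epimers) | C/C=C/C(O)C/C(O)=C1/C(=O)C(C)=C(OC)[C@@]2(C)OC(=O)[C@@](C)(NC(=O)OC(C)(C)C)[C@@H]12 | intermediate
17 | trifluoroacetate salt of the C7 primary amine with the (2E,4E)-sorbyl enol on C1 and the C4 methyl enol ether | C/C=C/C=C/C(O)=C1/C(=O)C(C)=C(OC)[C@@]2(C)OC(=O)[C@@](C)(N)[C@@H]12.OC(=O)C(F)(F)F | intermediate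
18 | (E)-4-(tert-butoxy)-4-oxobut-2-enoic acid (mono-tert-butyl fumarate) | CC(C)(C)OC(=O)/C=C/C(=O)O | starting material
19 | tert-butyl (E)-4-chloro-4-oxobut-2-enoate | CC(C)(C)OC(=O)/C=C/C(=O)Cl | intermediate (not isolated)
20 | tert-butyl ester and C4 methyl enol ether of sorbicillactone A | C/C=C/C=C/C(O)=C1/C(=O)C(C)=C(OC)[C@@]2(C)OC(=O)[C@@](C)(NC(=O)/C=C/C(=O)OC(C)(C)C)[C@@H]12 | intermediate
21 | sorbicillactone A | C/C=C/C=C/C(O)=C1/C(=O)C(C)=C(O)[C@@]2(C)OC(=O)[C@@](C)(NC(=O)/C=C/C(=O)O)[C@@H]12 | target

Total step count: 11. Longest linear sequence: 9 (steps 1–4, then 7–11); the enone branch (steps 5 and 6) joins at step 7.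

Steps most likely to fail

First, step 7. The C5–C6 bond joins a quaternary carbon to a carbon flanked by quaternary C7, so the addition may stall while the furan is lost by protodesilylation. The acyclic C7 centre steers the alkene face only weakly, so both faces may be used. The activated enone may also be captured at C6 by the carbamate carbonyl oxygen, and an open adduct may fragment by retro-Michael reaction on fluoride treatment. The fallback is an ionic two-stage sequence with isolation in between, setting out from 6 and 12. A Me3SiOTf-catalysed vinylogous Mukaiyama–Michael addition at −78 °C (or the uncatalysed addition at 12 kbar) and acidic aqueous work-up would give the open butenolide methyl ketone F1, and the C5/C6 diastereomers would be separated at this point. KOtBu in THF would then bring about Dieckmann-type attack of the C1 enolate on the butenolide carbonyl C2, cleavage of C2–O9 and transfer of the C5 alkoxide to C8, and the sequence comes back to the route at 14.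

Second, step 9. After ionisation of the allylic alcohol, the cation may be captured by the enol oxygen on C2 (closure to a fused dihydropyranone) or by trifluoroacetate instead of losing a proton, so that dehydration is incomplete or misdirected. The fallback accepts the ring closure and reverses it later with base, setting out from 16. The acid treatment is run through to the ring-closed ether, the fused 2-propenyl-2,3-dihydropyran-4-one amine trifluoroacetate F2 (the usual cyclodehydration of a δ-hydroxy-β-diketone). F2 is acylated as in step 10 to the amide F3; no enolised acyl group is free at that stage. DBU in MeCN then opens the pyranone by E1cB (retro-oxa-Michael, with the acyl-dione enolate as leaving group) to the thermodynamically preferred (E,E)-dienone, and acidification rejoins the route at 20.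

Third, step 10. Acylation of the hindered α-tertiary amine may be slow, which leaves time for the freed amine to condense with the neighbouring enolised acyl carbon (five-membered cyclic enaminone) or to add in conjugate fashion to the unsaturated acid chloride. The fallback uses a small saturated acyl donor and builds the alkene afterwards, setting out from 17. 2-(Diethoxyphosphoryl)acetyl chloride and iPr2NEt would give the phosphonoacetamide F4. A Horner–Wadsworth–Emmons reaction of F4 with tert-butyl glyoxylate (LiCl, DBU, MeCN) would then form the E-configured butenedioate unit, and the sequence comes back to the route at 20.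

Further compounds
F1 | step 7 | open butenolide methyl ketone (Michael adduct; C5, C6 and C7 configured as in 14) | CC(=O)C[C@H]([C@](C)(NC(=O)OC(C)(C)C)C(=O)OC)[C@]1(C)OC(=O)C(C)=C1OC
F2 | step 9 | fused 2-propenyl-2,3-dihydropyran-4-one amine trifluoroacetate (ring oxygen on C2, ether carbon epimers) | C/C=C/C1CC(=O)C2=C(O1)C(C)=C(OC)[C@@]3(C)OC(=O)[C@@](C)(N)[C@@H]23.OC(=O)C(F)(F)F
F3 | step 9 | N-[(E)-4-(tert-butoxy)-4-oxobut-2-enoyl] amide of the fused dihydropyranone | C/C=C/C1CC(=O)C2=C(O1)C(C)=C(OC)[C@@]3(C)OC(=O)[C@@](C)(NC(=O)/C=C/C(=O)OC(C)(C)C)[C@@H]23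
F4 | step 10 | N-[2-(diethoxyphosphoryl)acetyl] amide of the sorbyl lactone (C4 methyl enol ether) | C/C=C/C=C/C(O)=C1/C(=O)C(C)=C(OC)[C@@]2(C)OC(=O)[C@@](C)(NC(=O)CP(=O)(OCC)OCC)[C@@H]12
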